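The numbers were set for the occasion; what happens was integrated by code.

What a flask gives at the reading is a leftover: the target still standing is what was made minus what was lost, so I first asked where lost target went.

starting material 39 mM; reagent in the second phase 39.0 mM; protic impurity 3.90 mM; time 25 h; volume of the second phase over the first 1.0

    reagent in the reaction phase ⇌ reagent in the second phase, rate k1*([reagent in the reaction phase] - [reagent in the second phase]/K1) per volume of the first phase (K1 = 0.87, k1 = 2.61 h⁻¹)
    starting material + reagent in the reaction phase → target (k2 = 20.2 M⁻¹ h⁻¹)
    target ⇌ product in the second phase, rate k3*([target] - [product in the second phase]/K3) per volume of the first phase (K3 = 3.76, k3 = 1.04 h⁻¹)
    target → decomposed product (k4 = 1.04 h⁻¹)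
    starting material + target → side product (k5 = 6.57 M⁻¹ h⁻¹)
    starting material + protic impurity → quenched substrate (k6 = 102 M⁻¹ h⁻¹)

- epsilon: doubling the transfer coefficient of step 1, all else as stated
- delta: doubling the transfer coefficient of step 3, all else as stated
- gamma: doubling the amount of reagent in the second phase, all else as stated

- percent here means starting material units held: one side product counts as two
- what is said of target includes product in the second phase
- in the second phase: reagent in the second phase, product in the second phase; everything else is in the first
- charges count per volume of the first phase; a concentration in a rate is the amount of a species over the volume of its own phase; every rate counts per litre of the first phase
- run time (flask): 25 h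

- target and product in the second phase together at 25 h, in percent of the starting material charged
- the change that raises the amount of target and product in the second phase together at 25 h, in percent of the starting material charged most ("none" if none brings more than 2 percentage points) (epsilon / delta / gamma / none)
- amount of target and product in the second phase together at 25 h, in percent of the starting material charged, after epsilon

Target in the first phase could be lost in two ways, and both rates carry c(target). Decomposition ran at 1.04 h⁻¹ times c(target), and the side reaction at 6.57 M⁻¹ h⁻¹ times c(starting material) times c(target). When I divided the first rate by the second, c(target) dropped out and time went with it, which left 1.04 h⁻¹ over 6.57 M⁻¹ h⁻¹ times c(starting material). With c(starting material) at its charge of 39 mM this gave 4.06, which I carried as the fate ratio, target decomposed per target taken into side product, the selectivity factor between the two losses. At the charge, then, 80.2% of the target lost by these two ways went to decomposed product. With c(starting material) under the line, the ratio climbs as c(starting material) falls. The half-life of first-phase target by decomposition, 0.67 h, was also short against the 25 h of the run, so I expected heavy losses. The ratio has no time in it, though, so my reckoning stopped there, with no figure for y.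

The forecast put y at 4.2% (range 3.3% to 5.2%), yb at 4.25% (range 3.3% to 5.3%) and best at none, holding that “only the product made in the last several hours survives”.

The simulation gave y as 3.94%, yb as 3.88% and best as none, with changes of −0.058 percentage points for epsilon, −0.84 points for delta and −1.6 points for gamma. The forecast's y would have been wrong for a reading at 16.4 h, where y in this flask had moved by 5 points.

Decomposition was the main reason so little target stood in this flask: with it taken away, the run held 64.8% of target against 3.94%. Since one side product holds two units of starting material, this flask's total count at 25.0 h was 13.6 decomposed per side product, between the fate ratio of 4.06 at the charge and 133 at the starting material then left. The neighbouring flask with 160 mM of starting material had a fate ratio of 0.990 at its charge and 1.57 at its end, and its total count of decomposed per side product stood at 1.34.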